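**Plan**

- Retrosynthesis: the lactone O2–C1 bond is cut (enol lactonisation) and then the C3–C4 bond (acylation of a lateral benzylic anion), which leaves an ortho-toluate that carries the whole diaryl ether.
- Ring A is then cut across C4a–C8a, C8–C8a, C6–C7 and C5–C6 into a 2-diazo-3-oxo ester and an aryl ethynyl ether; the ynol ether goes back to a ring B phenol and trichloroethylene.
- Enabling feature: ring A (C4a, C5, C6, C7, C8, C8a) is a resorcinol monoether. The C6 hydroxyl is meta to the C8 aryloxy group, and C8a, between C8 and C4a, carries the lactone carbon C1. An ester-bearing vinylketene and an ynol ether give exactly this pattern.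
- Forward order: ring B is fully substituted first (from olivetol), ring A is built onto its ethynyl ether in one operation, the pyranone ring is closed last, and both benzyl ethers are removed in the final step.
- Stereochemistry: the target has no stereocentre. The racemic centres that appear on the way (a carbinol, a cyclobutenone carbon, a hemiaminal carbon) and the (E)-dichlorovinyl geometry are all erased.

Key step: step 9

Remark: locants C1–C8a are those of the isocoumarin (1H-isochromen-1-one). The ethyl ester is kept on the diazo component so that C1 arrives with ring A.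

**Route**

Step 1
Reactants: 1 olivetol (5-pentylbenzene-1,3-diol)
Product: 3 2,4-dihydroxy-6-pentylbenzaldehyde, via aryl iminium chloride 2 (not isolated)
Conditions: POCl3, DMF, 0 °C to rt; then H2O, 50 °C
Reagents that add atoms: N,N-dimethylformamide, CN(C)C=O; water, O
Why: Vilsmeier–Haack formylation of a 5-alkylresorcinol should go to the ring carbon ortho to one hydroxyl and para to the other (between OH and pentyl), as it does for orcinol, and hydrolysis of iminium salt 2 releases the aldehyde.

Step 2
Reactants: 3 2,4-dihydroxy-6-pentylbenzaldehyde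
Product: 4 2-hydroxy-4-methoxy-6-pentylbenzaldehyde
Conditions: MeI (1.05 equiv), K2CO3 (1.0 equiv), acetone, rt
Reagents that add atoms: iodomethane, CI
Why: Williamson etherification with one equivalent of base should take the more acidic, non-chelated 4-OH para to the formyl group, because the 2-OH is held in a hydrogen bond to the aldehyde.

Step 3
Reactants: 4 2-hydroxy-4-methoxy-6-pentylbenzaldehyde
Product: 5 2-(benzyloxy)-4-methoxy-6-pentylbenzaldehyde
Conditions: BnBr, K2CO3, DMF, 60 °C
Reagents that add atoms: benzyl bromide, BrCc1ccccc1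
Why: Williamson benzylation of the remaining chelated phenol under more forcing conditions fixes the future ring B hydroxyl as a benzyl ether that survives the organolithium and photochemical steps.

Step 4
Reactants: 5 2-(benzyloxy)-4-methoxy-6-pentylbenzaldehyde
Product: 7 2-(benzyloxy)-4-methoxy-6-pentylphenol, via aryl formate 6 (not isolated)
Conditions: mCPBA, CH2Cl2, 0 °C to rt; then K2CO3 (cat.), MeOH, rt
Reagents that add atoms: 3-chloroperbenzoic acid, OOC(=O)c1cccc(Cl)c1
Why: In this Baeyer–Villiger (Dakin-type) oxidation the electron-rich 2,4-dialkoxyaryl group should migrate in preference to hydride, and methanolysis of formate 6 places the free hydroxyl exactly between the benzyloxy and pentyl groups.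

Step 5
Reactants: 7 2-(benzyloxy)-4-methoxy-6-pentylphenol; 8 trichloroethylene
Product: 10 1-(benzyloxy)-2-{[(E)-1,2-dichloroethenyl]oxy}-5-methoxy-3-pentylbenzene, via dichloroacetylene 9 (not isolated)
Conditions: K2CO3, DMF, 70 °C
Reagents that add atoms: none
Why: Base-induced loss of HCl from trichloroethylene gives dichloroacetylene 9, and anti addition of the phenoxide to this linear electrophile (net nucleophilic vinylic substitution, the standard route to aryl (E)-1,2-dichlorovinyl ethers) should tolerate the two ortho substituents that would block an arylation.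

Step 6
Reactants: 10 1-(benzyloxy)-2-{[(E)-1,2-dichloroethenyl]oxy}-5-methoxy-3-pentylbenzene
Product: 13 1-(benzyloxy)-2-(ethynyloxy)-5-methoxy-3-pentylbenzene, via chloroethynyl ether 11 (not isolated), via lithium acetylide 12 (not isolated)
Conditions: n-BuLi (2.5 equiv), THF, −78 °C; then H2O, −78 to 0 °C
Reagents that add atoms: none
Why: This is the standard dichlorovinyl ether to ynol ether elimination, in which vinylic deprotonation and β-elimination give chloroalkyne 11, lithium–chlorine exchange gives acetylide 12, and protonation releases the terminal aryl ynol ether.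

Step 7
Reactants: 14 ethyl diazoacetate; 15 methacrolein
Product: 16 ethyl 2-diazo-3-hydroxy-4-methylpent-4-enoate (racemic)
Conditions: DBU (cat.), MeCN, 0 °C to rt
Reagents that add atoms: none
Why: Base-catalysed aldol-type addition of the diazoacetate carbanion to the aldehyde carbonyl (1,2-addition) is a standard route to β-hydroxy-α-diazo esters, and the racemic carbinol centre is removed in step 8.

Step 8
Reactants: 16 ethyl 2-diazo-3-hydroxy-4-methylpent-4-enoate
Product: 17 ethyl 2-diazo-4-methyl-3-oxopent-4-enoate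
Conditions: IBX, DMSO, rt
Reagents that add atoms: none
Why: IBX oxidation of the allylic secondary alcohol to the ketone is a known way to make 2-diazo-3-oxo esters and leaves the diazo group intact.

Step 9
Reactants: 17 ethyl 2-diazo-4-methyl-3-oxopent-4-enoate; 13 1-(benzyloxy)-2-(ethynyloxy)-5-methoxy-3-pentylbenzene
Product: 22 ethyl 2-[2-(benzyloxy)-4-methoxy-6-pentylphenoxy]-4-hydroxy-6-methylbenzoate, via vinylketene 18 (not isolated), via cyclobutenone 19 (not isolated), via dienylketene 20 (not isolated), via cyclohexadienone 21 (not isolated)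
Conditions: 17 (1.3 equiv), hν (300 nm, Pyrex), ClCH2CH2Cl, rt; then 80 °C
Reagents that add atoms: none
Why: Proposed new method: irradiation should expel N2 from 17 with a Wolff 1,2-shift of the isopropenyl group to the diazo carbon (the C4a–C8a bond), giving the ester-substituted vinylketene 18, which adds ynol ether 13 across its ketene C=C in a [2+2] cycloaddition to cyclobutenone 19 (C8–C8a and C6–C7); heating opens 19 by 4π electrocyclic ring opening to dienylketene 20, 6π electrocyclisation closes ring A at C5–C6 as cyclohexadienone 21, and enolisation gives phenol 22. The closest known reaction type is the Danheiser benzannulation of α-diazo enones (photochemical Wolff variant) with alkoxy- and siloxyacetylenes; what is not established is its use with a 2-diazo-3-oxo ester together with an aryl ethynyl ether, although the photochemical Wolff shift of 2-diazo-3-oxo esters to alkoxycarbonylketenes and [2+2] additions of such ketenes to electron-rich π bonds are each known. Ring A is closed by the thermal 6π electrocyclisation of 20, the four-membered ring of 19 being only a relay that is formed by [2+2] addition and opened again. No stereocentre results, since the quaternary carbon of 19 becomes trigonal on ring opening. The regiochemistry needed (CH terminus of 13 to the ketene carbonyl carbon, so that the aryloxy carbon lands on the ester-bearing carbon and the new hydroxyl ends meta to the aryloxy group) is secured by the polarisation of the partners, the oxygen-stabilised cationic character of the aryloxy carbon matching the enolate character of the ester-bearing ketene carbon. The geometry needed in 20 (ketene arm syn to the isopropenyl group, not to the ester, which could close to a 2-pyranone) is supplied by the reversibility of the 4π opening, which funnels material through the carbocyclic 6π closure.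

Step 10
Reactants: 22 ethyl 2-[2-(benzyloxy)-4-methoxy-6-pentylphenoxy]-4-hydroxy-6-methylbenzoate
Product: 23 ethyl 4-(benzyloxy)-2-[2-(benzyloxy)-4-methoxy-6-pentylphenoxy]-6-methylbenzoate
Conditions: BnBr, K2CO3, DMF, rt
Reagents that add atoms: benzyl bromide, BrCc1ccccc1
Why: Williamson etherification of the only free (and ester-acidified) phenol masks the acidic OH before the lateral metalation, with the same group as on ring B so that both can be removed together.

Step 11
Reactants: 24 hexanoyl chloride; 25 N,O-dimethylhydroxylamine hydrochloride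
Product: 26 N-methoxy-N-methylhexanamide
Conditions: K2CO3, H2O/CH2Cl2, 0 °C to rt
Reagents that add atoms: none
Why: Schotten–Baumann acylation of the liberated N,O-dimethylhydroxylamine by the acid chloride gives the Weinreb amide.

Step 12
Reactants: 23 ethyl 4-(benzyloxy)-2-[2-(benzyloxy)-4-methoxy-6-pentylphenoxy]-6-methylbenzoate; 26 N-methoxy-N-methylhexanamide
Product: 29 ethyl 4-(benzyloxy)-2-[2-(benzyloxy)-4-methoxy-6-pentylphenoxy]-6-(2-oxoheptyl)benzoate, via benzylic lithium species 27 (not isolated), via tetrahedral adduct 28 (not isolated)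
Conditions: LiN(i-Pr)2, THF, −78 °C; then 26, −78 to −40 °C; aq. HCl
Reagents that add atoms: none
Why: Lateral (benzylic) lithiation of the ortho-toluate, whose ester is shielded by two ortho substituents, gives the ester-stabilised anion 27, and the Weinreb ketone synthesis holds the product as chelated adduct 28 until work-up, so the C3–C4 bond forms without over-addition.

Step 13
Reactants: 29 ethyl 4-(benzyloxy)-2-[2-(benzyloxy)-4-methoxy-6-pentylphenoxy]-6-(2-oxoheptyl)benzoate
Product: 30 6-(benzyloxy)-8-[2-(benzyloxy)-4-methoxy-6-pentylphenoxy]-3-pentyl-1H-isochromen-1-one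
Conditions: TsOH·H2O (cat.), PhMe, reflux
Reagents that add atoms: none
Why: In this acid-catalysed enol lactonisation the enol oxygen of the aryl-conjugated ketone attacks the neighbouring ester (6-exo-trig acyl substitution, loss of ethanol), and acid is preferred to base so that Dieckmann-type C-cyclisation to a naphthalenediol is avoided.

Step 14
Reactants: 30 6-(benzyloxy)-8-[2-(benzyloxy)-4-methoxy-6-pentylphenoxy]-3-pentyl-1H-isochromen-1-one
Product: 32 6-hydroxy-8-(2-hydroxy-4-methoxy-6-pentylphenoxy)-3-pentyl-1H-isochromen-1-one, via bis(dichloroboryl) ether 31 (not isolated)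
Conditions: BCl3, C6HMe5, CH2Cl2, −78 °C; then H2O
Reagents that add atoms: none
Why: Lewis-acid cleavage of aryl benzyl ethers by BCl3, with pentamethylbenzene as benzyl cation scavenger, should at −78 °C spare the non-chelated aryl methyl ether, the diaryl ether and the C3–C4 double bond that hydrogenolysis could reduce.

**Compound list**

1 | olivetol (5-pentylbenzene-1,3-diol) | CCCCCc1cc(O)cc(O)c1 | starting material
2 | [(2,4-dihydroxy-6-pentylphenyl)methylidene]dimethylammonium chloride | CCCCCc1cc(O)cc(O)c1C=[N+](C)C.[Cl-] | intermediate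
3 | 2,4-dihydroxy-6-pentylbenzaldehyde | CCCCCc1cc(O)cc(O)c1C=O | intermediate
4 | 2-hydroxy-4-methoxy-6-pentylbenzaldehyde | CCCCCc1cc(OC)cc(O)c1C=O | intermediate
5 | 2-(benzyloxy)-4-methoxy-6-pentylbenzaldehyde | CCCCCc1cc(OC)cc(OCc2ccccc2)c1C=O | intermediate
6 | 2-(benzyloxy)-4-methoxy-6-pentylphenyl formate | CCCCCc1cc(OC)cc(OCc2ccccc2)c1OC=O | intermediate
7 | 2-(benzyloxy)-4-methoxy-6-pentylphenol | CCCCCc1cc(OC)cc(OCc2ccccc2)c1O | intermediate
8 | trichloroethylene | ClC=C(Cl)Cl | starting material
9 | dichloroacetylene | ClC#CCl | intermediate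
10 | 1-(benzyloxy)-2-{[(E)-1,2-dichloroethenyl]oxy}-5-methoxy-3-pentylbenzene | CCCCCc1cc(OC)cc(OCc2ccccc2)c1O/C(Cl)=C\Cl | intermediate
11 | 1-(benzyloxy)-2-[(chloroethynyl)oxy]-5-methoxy-3-pentylbenzene | CCCCCc1cc(OC)cc(OCc2ccccc2)c1OC#CCl | intermediate
12 | lithium [2-(benzyloxy)-4-methoxy-6-pentylphenoxy]acetylide | CCCCCc1cc(OC)cc(OCc2ccccc2)c1OC#C[Li] | intermediate
13 | 1-(benzyloxy)-2-(ethynyloxy)-5-methoxy-3-pentylbenzene | CCCCCc1cc(OC)cc(OCc2ccccc2)c1OC#C | intermediate
14 | ethyl diazoacetate | CCOC(=O)C=[N+]=[N-] | starting material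
15 | methacrolein | CC(=C)C=O | starting material
16 | ethyl 2-diazo-3-hydroxy-4-methylpent-4-enoate (racemic) | CCOC(=O)C(=[N+]=[N-])C(O)C(C)=C | intermediate
17 | ethyl 2-diazo-4-methyl-3-oxopent-4-enoate | CCOC(=O)C(=[N+]=[N-])C(=O)C(C)=C | intermediate
18 | ethyl 3-methyl-2-(oxomethylidene)but-3-enoate | CCOC(=O)C(=C=O)C(C)=C | intermediate
19 | ethyl 2-[2-(benzyloxy)-4-methoxy-6-pentylphenoxy]-4-oxo-1-(prop-1-en-2-yl)cyclobut-2-ene-1-carboxylate (racemic) | CCOC(=O)C1(C(C)=C)C(=O)C=C1Oc1c(CCCCC)cc(OC)cc1OCc1ccccc1 | intermediate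
20 | ethyl (2Z)-3-[2-(benzyloxy)-4-methoxy-6-pentylphenoxy]-5-oxo-2-(prop-1-en-2-yl)penta-2,4-dienoate | CCOC(=O)/C(C(C)=C)=C(/C=C=O)Oc1c(CCCCC)cc(OC)cc1OCc1ccccc1 | intermediate
21 | ethyl 6-[2-(benzyloxy)-4-methoxy-6-pentylphenoxy]-2-methyl-4-oxocyclohexa-1,5-diene-1-carboxylate | CCOC(=O)C1=C(C)CC(=O)C=C1Oc1c(CCCCC)cc(OC)cc1OCc1ccccc1 | intermediate
22 | ethyl 2-[2-(benzyloxy)-4-methoxy-6-pentylphenoxy]-4-hydroxy-6-methylbenzoate | CCOC(=O)c1c(C)cc(O)cc1Oc1c(CCCCC)cc(OC)cc1OCc1ccccc1 | intermediate
23 | ethyl 4-(benzyloxy)-2-[2-(benzyloxy)-4-methoxy-6-pentylphenoxy]-6-methylbenzoate | CCOC(=O)c1c(C)cc(OCc2ccccc2)cc1Oc1c(CCCCC)cc(OC)cc1OCc1ccccc1 | intermediate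
24 | hexanoyl chloride | CCCCCC(=O)Cl | starting material
25 | N,O-dimethylhydroxylamine hydrochloride | CNOC.Cl | starting material
26 | N-methoxy-N-methylhexanamide | CCCCCC(=O)N(C)OC | intermediate
27 | ethyl 4-(benzyloxy)-2-[2-(benzyloxy)-4-methoxy-6-pentylphenoxy]-6-(lithiomethyl)benzoate | CCOC(=O)c1c(C[Li])cc(OCc2ccccc2)cc1Oc1c(CCCCC)cc(OC)cc1OCc1ccccc1 | intermediate
28 | ethyl 4-(benzyloxy)-2-[2-(benzyloxy)-4-methoxy-6-pentylphenoxy]-6-{2-(lithiooxy)-2-[methoxy(methyl)amino]heptyl}benzoate (racemic) | CCOC(=O)c1c(CC(O[Li])(CCCCC)N(C)OC)cc(OCc2ccccc2)cc1Oc1c(CCCCC)cc(OC)cc1OCc1ccccc1 | intermediate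
29 | ethyl 4-(benzyloxy)-2-[2-(benzyloxy)-4-methoxy-6-pentylphenoxy]-6-(2-oxoheptyl)benzoate | CCOC(=O)c1c(CC(=O)CCCCC)cc(OCc2ccccc2)cc1Oc1c(CCCCC)cc(OC)cc1OCc1ccccc1 | intermediate
30 | 6-(benzyloxy)-8-[2-(benzyloxy)-4-methoxy-6-pentylphenoxy]-3-pentyl-1H-isochromen-1-one | CCCCCc1cc2cc(OCc3ccccc3)cc(Oc3c(OCc4ccccc4)cc(OC)cc3CCCCC)c2c(=O)o1 | intermediate
31 | 6-[(dichloroboranyl)oxy]-8-{2-[(dichloroboranyl)oxy]-4-methoxy-6-pentylphenoxy}-3-pentyl-1H-isochromen-1-one | CCCCCc1cc2cc(OB(Cl)Cl)cc(Oc3c(OB(Cl)Cl)cc(OC)cc3CCCCC)c2c(=O)o1 | intermediate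
32 | 6-hydroxy-8-(2-hydroxy-4-methoxy-6-pentylphenoxy)-3-pentyl-1H-isochromen-1-one | CCCCCc1cc2cc(O)cc(Oc3c(O)cc(OC)cc3CCCCC)c2c(=O)o1 | target

**Step count and risks**

Total step count: 14. Longest linear sequence: 11 steps (steps 1–6, 9, 10, 12, 13, 14, from olivetol 1 to target 32).

Steps most likely to fail:

1. Step 9 (Proposed new method). Several processes could divert it:
   - an inefficient Wolff shift of the acceptor-stabilised diazo compound;
   - hetero-[4+2] addition of the ester-substituted ketene to the ynol ether in place of [2+2] addition;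
   - oxa-6π closure of the wrong dienylketene geometry to a 2-pyranone;
   - acylation of the product phenol by excess ketene.

   The fallback uses known chemistry and makes the diaryl ether by Pd-catalysed C–O coupling onto a preformed ring A. It sets out from phenol 7. Commercial ethyl 2,4-dihydroxy-6-methylbenzoate F1 would be benzylated at its non-chelated 4-OH (BnBr, K2CO3, acetone) to ethyl 4-(benzyloxy)-2-hydroxy-6-methylbenzoate F2. Tf2O and pyridine would convert this into ethyl 4-(benzyloxy)-2-methyl-6-{[(trifluoromethyl)sulfonyl]oxy}benzoate F3. Coupling of F3 with 7 (Pd(OAc)2, di-tert-butyl(2′,4′,6′-triisopropylbiphenyl-2-yl)phosphine, K3PO4, toluene, 100 °C; Buchwald–Hartwig-type diaryl ether synthesis) would give 23 directly, and the route is rejoined there before step 12.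

2. Step 6. The terminal aryl ethynyl ether could be lost by polymerisation or hydration during work-up and concentration, and excess n-BuLi could metalate positions other than the vinylic C–H.

   The fallback sets out from 10 and carries a silyl-capped alkyne through the annulation. Acetylide 12 would be quenched with Me3SiCl instead of water to give the storable {[2-(benzyloxy)-4-methoxy-6-pentylphenoxy]ethynyl}(trimethyl)silane F4. The silicon-bearing carbon stays the nucleophilic terminus, so F4 would be combined with 17 under the conditions of step 9. The sequence would run through vinylketene 18, the silylated cyclobutenone F5, the silylated dienylketene F6 and the silylated cyclohexadienone F7, and give ethyl 2-[2-(benzyloxy)-4-methoxy-6-pentylphenoxy]-4-hydroxy-6-methyl-3-(trimethylsilyl)benzoate F8. Ipso-protodesilylation of this activated aryl silane (CF3CO2H, CH2Cl2, 0 °C) would return to 22, where the route continues with step 10.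

3. Step 12. The basic benzylic anion 27 could take a proton from the enolisable amide 26 (returning 23), or slow acylation could let 27 condense with the ester of unreacted 23.

   The fallback sets out from 23 and forms the C3–C4 bond at the alcohol oxidation level. Anion 27 would be trapped at −78 °C with the more electrophilic hexanal (CCCCCC=O) to give the lithium alkoxide F9. Quenching cold with AcOH, before lactonisation can occur, would give ethyl 4-(benzyloxy)-2-[2-(benzyloxy)-4-methoxy-6-pentylphenoxy]-6-(2-hydroxyheptyl)benzoate F10 (racemic). Dess–Martin oxidation of the secondary alcohol would give keto ester 29, where the route is rejoined before step 13.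

**Further compounds**

F1 | step 9 | ethyl 2,4-dihydroxy-6-methylbenzoate (ethyl orsellinate, purchased) | CCOC(=O)c1c(C)cc(O)cc1O
F2 | step 9 | ethyl 4-(benzyloxy)-2-hydroxy-6-methylbenzoate | CCOC(=O)c1c(C)cc(OCc2ccccc2)cc1O
F3 | step 9 | ethyl 4-(benzyloxy)-2-methyl-6-{[(trifluoromethyl)sulfonyl]oxy}benzoate | CCOC(=O)c1c(C)cc(OCc2ccccc2)cc1OS(=O)(=O)C(F)(F)F
F4 | step 6 | {[2-(benzyloxy)-4-methoxy-6-pentylphenoxy]ethynyl}(trimethyl)silane | CCCCCc1cc(OC)cc(OCc2ccccc2)c1OC#C[Si](C)(C)C
F5 | step 6 | ethyl 2-[2-(benzyloxy)-4-methoxy-6-pentylphenoxy]-4-oxo-1-(prop-1-en-2-yl)-3-(trimethylsilyl)cyclobut-2-ene-1-carboxylate (racemic) | CCOC(=O)C1(C(C)=C)C(=O)C([Si](C)(C)C)=C1Oc1c(CCCCC)cc(OC)cc1OCc1ccccc1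
F6 | step 6 | ethyl (2Z)-3-[2-(benzyloxy)-4-methoxy-6-pentylphenoxy]-5-oxo-2-(prop-1-en-2-yl)-4-(trimethylsilyl)penta-2,4-dienoate | CCOC(=O)/C(C(C)=C)=C(/C(=C=O)[Si](C)(C)C)Oc1c(CCCCC)cc(OC)cc1OCc1ccccc1
F7 | step 6 | ethyl 6-[2-(benzyloxy)-4-methoxy-6-pentylphenoxy]-2-methyl-4-oxo-5-(trimethylsilyl)cyclohexa-1,5-diene-1-carboxylate | CCOC(=O)C1=C(C)CC(=O)C([Si](C)(C)C)=C1Oc1c(CCCCC)cc(OC)cc1OCc1ccccc1
F8 | step 6 | ethyl 2-[2-(benzyloxy)-4-methoxy-6-pentylphenoxy]-4-hydroxy-6-methyl-3-(trimethylsilyl)benzoate | CCOC(=O)c1c(C)cc(O)c([Si](C)(C)C)c1Oc1c(CCCCC)cc(OC)cc1OCc1ccccc1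
F9 | step 12 | ethyl 4-(benzyloxy)-2-[2-(benzyloxy)-4-methoxy-6-pentylphenoxy]-6-[2-(lithiooxy)heptyl]benzoate (racemic) | CCOC(=O)c1c(CC(O[Li])CCCCC)cc(OCc2ccccc2)cc1Oc1c(CCCCC)cc(OC)cc1OCc1ccccc1
F10 | step 12 | ethyl 4-(benzyloxy)-2-[2-(benzyloxy)-4-methoxy-6-pentylphenoxy]-6-(2-hydroxyheptyl)benzoate (racemic) | CCOC(=O)c1c(CC(O)CCCCC)cc(OCc2ccccc2)cc1Oc1c(CCCCC)cc(OC)cc1OCc1ccccc1
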